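The chain is cut on both sides of C13 (numbered from the carboxyl carbon), at C12–C13 and C13–C14. C13 is the centre of the thirteen-CH2 tether C7–C19 that joins the C5≡C6 alkyne to C2 of the furan ring, so each flank is a (CH2)6 unit and both can come from 1-bromo-6-chlorohexane. In the key step bis(phenylsulfonyl)methane, a CH2 dianion synthon, is alkylated in one flask by methyl 12-iodododec-5-ynoate and then by 2-(6-iodohexyl)furan, which completes the C23 skeleton in a single operation. The precursors are therefore two unbranched primary iodides, one carrying the ynoate and one the furan; both sulfonyl groups are removed reductively afterwards.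

Key step: step 6

Remark on the chemistry: the target, 19-(furan-2-yl)nonadec-5-ynoic acid, has no stereocentre and no stereogenic double bond, so it is achiral and no enantiocontrol is needed. All structures were checked by atom count (C1–C12 arm, C13 linchpin, C14–C19 arm plus furan) and needed no correction.

Step 1
Reactants: 1 hex-5-ynoic acid; 2 1-bromo-6-chlorohexane
Product: 4 12-chlorododec-5-ynoic acid, via dilithiated hex-5-ynoate 3 (not isolated)
Conditions: n-BuLi (2.1 equiv), THF–DMPU, −78 → 0 °C; then 2 (1.1 equiv), 0 °C → rt; cold dil. HCl work-up
Reagents that add atoms: none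
Why: Two equivalents of base should give the carboxylate–acetylide dianion, whose acetylide carbon is by far the stronger nucleophile and displaces bromide in an SN2 acetylide alkylation, while the much poorer chloride leaving group stays as the handle for later exchange.

Step 2
Reactants: 4 12-chlorododec-5-ynoic acid
Product: 5 methyl 12-chlorododec-5-ynoate
Conditions: MeOH, cat. H2SO4, reflux
Reagents that add atoms: methanol, CO
Why: Fischer esterification in excess methanol leaves the internal alkyne and the primary chloride untouched; the methyl ester is chosen because exchange with methoxide in the later magnesium/methanol step is degenerate.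

Step 3
Reactants: 5 methyl 12-chlorododec-5-ynoate
Product: 6 methyl 12-iodododec-5-ynoate
Conditions: NaI (4 equiv), 2-butanone, 80 °C, dark
Reagents that add atoms: sodium iodide, [Na+].[I-]
Why: Finkelstein halide exchange (SN2 by iodide) is driven by precipitation of sodium chloride from the ketone solvent, with ester and alkyne as spectators.

Step 4
Reactants: 7 furan; 2 1-bromo-6-chlorohexane
Product: 9 2-(6-chlorohexyl)furan, via 2-lithiofuran 8 (not isolated)
Conditions: 7 (1.3 equiv), n-BuLi (1.0 equiv), THF, −78 → 0 °C; then 2, −78 °C → rt
Reagents that add atoms: none
Why: Furan is lithiated at C2, the most acidic position next to oxygen, and the heteroaryllithium should displace bromide selectively over chloride in an SN2 alkylation; excess furan suppresses 2,5-disubstitution.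

Step 5
Reactants: 9 2-(6-chlorohexyl)furan
Product: 10 2-(6-iodohexyl)furan
Conditions: NaI (4 equiv), NaHCO3 (cat.), 2-butanone, 80 °C, dark
Reagents that add atoms: sodium iodide, [Na+].[I-]
Why: Finkelstein exchange under neutral, slightly buffered conditions suits the acid-sensitive 2-alkylfuran and should give the primary iodide cleanly.

Step 6
Reactants: 11 bis(phenylsulfonyl)methane; 6 methyl 12-iodododec-5-ynoate; 10 2-(6-iodohexyl)furan
Product: 13 methyl 19-(furan-2-yl)-13,13-bis(phenylsulfonyl)nonadec-5-ynoate, via mono-alkylated bis-sulfone 12 (not isolated)
Conditions: 11 (1.05 equiv), K2CO3 (1.5 equiv), dry DMF, 40 °C, slow addition of 6 (1.0 equiv); then 10 (1.2 equiv), Cs2CO3 (2 equiv), 75 °C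
Reagents that add atoms: none
Why: Carbonate deprotonates the doubly sulfonyl-activated CH2 of 11 (pKa about 12 in DMSO) and the soft carbanion displaces iodide from C12 of 6 by SN2 to give 12; the remaining methine of 12, less acidic and more hindered, is then deprotonated by caesium carbonate and on heating its tertiary carbanion displaces iodide from 10, so that C12–C13 and C13–C14 are both made in one flask. The closest known reaction type is the sequential dialkylation of an active-methylene compound, here a gem-bis-sulfone serving as a CH2 dianion equivalent. No ring is closed, and the new quaternary carbon carries two identical sulfonyl groups, so no stereocentre arises. The selectivity needed is hetero- over homo-dialkylation: it should be secured by adding 6 slowly as the limiting partner at the lower temperature, where the anion of 12 hardly alkylates, and only then supplying 10, the stronger base and heat. Chemoselectivity rests on the acidity of the bis-sulfone, which lets carbonate bases do all the work without enolising the methyl ester, shifting the C5≡C6 triple bond or affecting the furan.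

Step 7
Reactants: 13 methyl 19-(furan-2-yl)-13,13-bis(phenylsulfonyl)nonadec-5-ynoate
Product: 15 methyl 19-(furan-2-yl)nonadec-5-ynoate, via mono-sulfone 14 (not isolated)
Conditions: Mg turnings (20 equiv, activated with cat. I2), MeOH–THF, rt → 50 °C; aq. NH4Cl work-up
Reagents that add atoms: none
Why: In this dissolving-metal reductive desulfonylation, electron transfer from magnesium into each sulfone should fragment the C–S bond with loss of benzenesulfinate and protonation at carbon by methanol, first to the mono-sulfone and then to the C13 methylene; the isolated dialkyl alkyne and the furan are not reducible under these conditions and methoxide can only exchange the methyl ester with itself.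

Step 8
Reactants: 15 methyl 19-(furan-2-yl)nonadec-5-ynoate
Product: 16 19-(furan-2-yl)nonadec-5-ynoic acid
Conditions: LiOH·H2O (3 equiv), THF–MeOH–H2O, rt; then 1 M HCl to pH 4, 0 °C
Reagents that add atoms: lithium hydroxide, [Li+].[OH-]
Why: Saponification (BAc2 ester hydrolysis) at room temperature is too mild to isomerise the skipped-free internal alkyne or harm the furan, and brief cold acidification to pH 4 should liberate the acid without opening the 2-alkylfuran.

Compound list
1 | hex-5-ynoic acid | C#CCCCC(=O)O | starting material
2 | 1-bromo-6-chlorohexane | ClCCCCCCBr | starting material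
3 | lithium 6-lithiohex-5-ynoate (carboxylate–acetylide dianion, formed in situ) | [Li]C#CCCCC(=O)O[Li] | intermediate
4 | 12-chlorododec-5-ynoic acid | OC(=O)CCCC#CCCCCCCCl | intermediate
5 | methyl 12-chlorododec-5-ynoate | COC(=O)CCCC#CCCCCCCCl | intermediate
6 | methyl 12-iodododec-5-ynoate | COC(=O)CCCC#CCCCCCCI | intermediate
7 | furan | c1ccoc1 | starting material
8 | 2-lithiofuran (formed in situ) | [Li]c1ccco1 | intermediate
9 | 2-(6-chlorohexyl)furan | ClCCCCCCc1ccco1 | intermediate
10 | 2-(6-iodohexyl)furan | ICCCCCCc1ccco1 | intermediate
11 | bis(phenylsulfonyl)methane | O=S(=O)(CS(=O)(=O)c1ccccc1)c1ccccc1 | starting material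
12 | methyl 13,13-bis(phenylsulfonyl)tridec-5-ynoate (formed in situ) | COC(=O)CCCC#CCCCCCCC(S(=O)(=O)c1ccccc1)S(=O)(=O)c1ccccc1 | intermediate
13 | methyl 19-(furan-2-yl)-13,13-bis(phenylsulfonyl)nonadec-5-ynoate | COC(=O)CCCC#CCCCCCCC(CCCCCCc1ccco1)(S(=O)(=O)c1ccccc1)S(=O)(=O)c1ccccc1 | intermediate
14 | methyl 19-(furan-2-yl)-13-(phenylsulfonyl)nonadec-5-ynoate (racemic at C13, formed in situ) | COC(=O)CCCC#CCCCCCCC(CCCCCCc1ccco1)S(=O)(=O)c1ccccc1 | intermediate
15 | methyl 19-(furan-2-yl)nonadec-5-ynoate | COC(=O)CCCC#CCCCCCCCCCCCCCc1ccco1 | intermediate
16 | 19-(furan-2-yl)nonadec-5-ynoic acid | O=C(O)CCCC#CCCCCCCCCCCCCCc1ccco1 | target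

Total step count: 8. Longest linear sequence: 6 steps (steps 1, 2, 3, 6, 7, 8); the furan arm (steps 4, 5) is made in parallel.

Steps most likely to fail

Step 6. The process at risk is scrambling of the two arms on the linchpin: the first iodide may add twice, or unreacted linchpin may capture the second iodide. The second SN2 at the hindered tertiary carbanion may also stall until the conditions begin to enolise or cleave the ester. Fallback: the one-flask mode is given up and the arms are introduced in the opposite order in two separate operations. Setting out from 11 and 10, an excess of 11 (2.5 equiv; NaH 1.2 equiv, THF–DMF, rt) should be mono-alkylated to 2-[7,7-bis(phenylsulfonyl)heptyl]furan F1, which is isolated and freed from surplus 11. F1 is then converted with exactly one equivalent of NaH in THF at 0 °C into its sodium salt F2, so that no free base meets the ester. DMF and 6 are added and the mixture is warmed to 50 °C, which should bring the route back at 13.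

Step 7. The process at risk is a reduction that stops after the first C–S cleavage, because the remaining secondary alkyl sulfone is much harder to reduce than the gem-disulfone. Passivation of the magnesium surface could have the same effect, and forcing the reaction could begin to touch the alkyne. Fallback: a sulfur-free construction of the C12–C13 bond. Setting out from 7 by way of 8 (as in step 4), alkylation with 1-bromo-7-chloroheptane F3 (THF, −78 °C → rt) should give 2-(7-chloroheptyl)furan F4. Magnesium in THF converts it into [7-(furan-2-yl)heptyl]magnesium chloride F5. This is coupled with iodide 6 under copper catalysis (Li2CuCl4 3 mol %, NMP, THF, 0 °C), an sp3–sp3 Kumada-type coupling that tolerates esters at this temperature, and the route is rejoined at 15.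

Step 1. The process at risk is aggregation and precipitation of the dilithio species, leading to slow or incomplete C-alkylation and to competing O-alkylation of the carboxylate. Fallback: C1 is carried at the alcohol oxidation level. Setting out from 2 and commercial hex-5-yn-1-ol F6, double deprotonation (n-BuLi 2.1 equiv, THF–DMPU, −78 → 0 °C) gives the dilithium alkoxide–acetylide of hex-5-yn-1-ol F7. Its acetylide carbon should be alkylated by 2 to give 12-chlorododec-5-yn-1-ol F8, the lithium alkoxide being a poor nucleophile in THF. Oxidation of the primary alcohol (TEMPO cat., PhI(OAc)2, MeCN–water, rt) should then return the route at 4.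

Further compounds
F1 | step 6 | 2-[7,7-bis(phenylsulfonyl)heptyl]furan | O=S(=O)(C(CCCCCCc1ccco1)S(=O)(=O)c1ccccc1)c1ccccc1
F2 | step 6 | sodium salt of 2-[7,7-bis(phenylsulfonyl)heptyl]furan | [Na+].O=S(=O)([C-](CCCCCCc1ccco1)S(=O)(=O)c1ccccc1)c1ccccc1
F3 | step 7 | 1-bromo-7-chloroheptane | ClCCCCCCCBr
F4 | step 7 | 2-(7-chloroheptyl)furan | ClCCCCCCCc1ccco1
F5 | step 7 | [7-(furan-2-yl)heptyl]magnesium chloride | Cl[Mg]CCCCCCCc1ccco1
F6 | step 1 | hex-5-yn-1-ol | C#CCCCCO
F7 | step 1 | dilithium alkoxide–acetylide of hex-5-yn-1-ol | [Li]C#CCCCCO[Li]
F8 | step 1 | 12-chlorododec-5-yn-1-ol | OCCCCC#CCCCCCCCl
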